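**Retrosynthetic overview**

1. Germacrane numbering: carbocycle C1–C10, C1=C10 (Z, C14H2O on C10), oxiranes C2–C3 (trans) and C4(Me)–C5 (cis), butenolide C6–O–C12(=O)–C11=C7, C13H2OAc on C11. The strategy rests on C8 and C9, a syn (threo) pair of acyloxy ring carbons between the carbonyl-level butenolide carbon C7 and C10 of the ring alkene; C8–C9 is therefore the aldol bond of a C7 alkoxymethyl ketone and a C9 (Z)-enal.
2. Disconnections: butenolide by intramolecular Horner–Wadsworth–Emmons reaction of a C6 phosphonoester onto the C7 ketone; C8–C9 by ring-closing aldol addition; C1=C10 by ester aldol/elimination; C2–C3 oxirane by Sharpless epoxidation; C4–C5 oxirane by hydroxyl-directed epoxidation; the C3–C8 segment by a vinylogous Mukaiyama aldol of a 2-silyloxyfuran (C6–C7 bond).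
3. C3 and C6 are cis on the C4–C5 oxirane, so a (Z)-C4=C5 alkene is required; it is taken from a butenolide ring, which also carries C6.
4. Ring order: C4–C5 oxirane, C2–C3 oxirane, ten-membered carbocycle, butenolide; the glycidate oxirane arrives with its acid.

Key step: step 20

Remarks: PMB = 4-methoxybenzyl, TES = triethylsilyl, TBS = tert-butyldimethylsilyl, Sen = 3-methylbut-2-enoyl, Ph-pybox = 2,6-bis(4-phenyl-4,5-dihydrooxazol-2-yl)pyridine; germacrane locants are used from 13 on. Compounds 1, 2, 6, 12, 19, 26, 33 and 38 are purchased.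
Assumption: the (S,S)-Ph-pybox copper catalyst is taken to attack the si face of the chelated aldehyde and to give the anti adduct (5S,1'R); if the sense is opposite, the (R,R) ligand is used, since only C6 is carried on.

**Route**

Step 1
Reactants: 1 4-methoxybenzyl alcohol; 2 3-bromoprop-1-ene (allyl bromide)
Product: 3 1-methoxy-4-[(prop-2-en-1-yloxy)methyl]benzene (allyl PMB ether)
Conditions: NaH, n-Bu4NI (cat.), THF, 0 °C → rt
Reagents that add atoms: none
Why: Williamson etherification of the sodium benzylic alkoxide with the allylic bromide (SN2), with no stereocentre involved.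

Step 2
Reactants: 3 allyl PMB ether
Product: 5 2-(PMB-oxy)acetaldehyde, via ozonide 4 (not isolated)
Conditions: O3, CH2Cl2, −78 °C (stopped at the end point); then PPh3, −78 °C → rt
Reagents that add atoms: ozone, [O-][O+]=O
Why: Ozonolysis of the terminal alkene with reductive work-up gives the α-alkoxy aldehyde and formaldehyde, and the low temperature and stopping at the end point spare the anisyl ring.

Step 3
Reactants: 6 3-methylfuran-2(5H)-one
Product: 7 trimethyl[(3-methylfuran-2-yl)oxy]silane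
Conditions: Me3SiOTf, Et3N, Et2O, 0 °C
Reagents that add atoms: trimethylsilyl trifluoromethanesulfonate, C[Si](C)(C)OS(=O)(=O)C(F)(F)F
Why: Soft enolisation and O-silylation of the butenolide give the aromatic 2-silyloxyfuran (dienol silyl ether formation).

Step 4
Reactants: 7 trimethyl[(3-methylfuran-2-yl)oxy]silane; 5 2-(PMB-oxy)acetaldehyde
Product: 9 (5S)-5-[(1R)-1-hydroxy-2-(PMB-oxy)ethyl]-3-methylfuran-2(5H)-one, via O-trimethylsilyl adduct 8 (not isolated)
Conditions: [Cu((S,S)-Ph-pybox)](SbF6)2 (10 mol %), CH2Cl2, −78 °C; then 1 M HCl, THF, 0 °C; the anti adduct is separated from any syn isomer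
Reagents that add atoms: none
Why: Catalytic enantioselective vinylogous Mukaiyama aldol addition in which the aldehyde chelates divalent copper through carbonyl and ether oxygens, the ligand phenyl blocks one aldehyde face and the furan adds through C5 in an open anti-selective transition state, setting C6 (5S) and C7 (1'R, removed later).

Step 5
Reactants: 9 butenolide alcohol
Product: 10 (5S)-3-methyl-5-[(1R)-2-(PMB-oxy)-1-(TES-oxy)ethyl]furan-2(5H)-one
Conditions: Et3SiCl, imidazole, DMF, 0 °C → rt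
Reagents that add atoms: chlorotriethylsilane, CC[Si](Cl)(CC)CC
Why: Standard silylation of the secondary C7 hydroxyl, which must be masked differently from the later C6 silyl ether.

Step 6
Reactants: 10 TES-protected butenolide
Product: 11 (5S)-3-methyl-5-[(1R)-2-(PMB-oxy)-1-(TES-oxy)ethyl]-2,5-dihydrofuran-2-ol (anomers)
Conditions: (i-Bu)2AlH (1.1 equiv), CH2Cl2, −78 °C; aq. KNaC4H4O6 (potassium sodium tartrate)
Reagents that add atoms: none
Why: Partial reduction of the lactone stops at the aluminium hemiacetal at −78 °C and gives the lactol, whose anomeric centre is lost in the next step.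

Step 7
Reactants: 11 lactol; 12 ethyl (triphenyl-λ5-phosphanylidene)acetate
Product: 13 ethyl (2E,4Z,6S,7R)-6-hydroxy-4-methyl-8-(PMB-oxy)-7-(TES-oxy)octa-2,4-dienoate
Conditions: toluene, 40 °C
Reagents that add atoms: none
Why: Wittig olefination of the ring-opened (Z)-γ-hydroxy enal tautomer with a stabilised ylide gives the 2E alkene, while the 4Z geometry is inherited from the ring.

Step 8
Reactants: 13 hydroxy dienoate
Product: 14 ethyl (2E)-4,5-epoxy-6-hydroxy-4-methyl-8-(PMB-oxy)-7-(TES-oxy)oct-2-enoate, cis-oxirane with its oxygen syn (threo) to the C6 hydroxyl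
Conditions: m-CPBA, NaHCO3, CH2Cl2, 0 °C
Reagents that add atoms: 3-chloroperoxybenzoic acid, OOC(=O)c1cccc(Cl)c1
Why: Hydroxyl-directed peracid epoxidation of the distal, electron-richer trisubstituted alkene, in which A(1,3) strain between C6 and the cis C3 substituent places C6–H in the alkene plane so that the hydrogen-bonded peracid is delivered to the face bearing the hydroxyl, setting C4 and C5 threo to C6.

Step 9
Reactants: 14 epoxy alcohol
Product: 15 6-O-TBS ether of 14
Conditions: t-BuMe2SiOTf, 2,6-lutidine, CH2Cl2, −78 °C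
Reagents that add atoms: tert-butyldimethylsilyl trifluoromethanesulfonate, CC(C)(C)[Si](C)(C)OS(=O)(=O)C(F)(F)F
Why: Silyl triflate silylation of the hindered C6 hydroxyl at low temperature with a hindered base leaves the vinyl oxirane untouched.

Step 10
Reactants: 15 TBS-protected epoxy enoate
Product: 16 (2E)-4,5-epoxy-4-methyl-8-(PMB-oxy)-6-(TBS-oxy)-7-(TES-oxy)oct-2-en-1-ol
Conditions: (i-Bu)2AlH (2.2 equiv), CH2Cl2, −78 °C
Reagents that add atoms: none
Why: 1,2-Reduction of the enoate to the allylic alcohol by (i-Bu)2AlH at −78 °C, which leaves the γ,δ-oxirane intact.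

Step 11
Reactants: 16 epoxy allylic alcohol
Product: 17 (2R,3S,4S,5S,6S,7R)-2,3:4,5-diepoxy-4-methyl-8-(PMB-oxy)-6-(TBS-oxy)-7-(TES-oxy)octan-1-ol
Conditions: Ti(Oi-Pr)4, D-(−)-diisopropyl tartrate, t-BuOOH, 4 Å molecular sieves, CH2Cl2, −20 °C
Reagents that add atoms: tert-butyl hydroperoxide, CC(C)(C)OO
Why: Sharpless asymmetric epoxidation of the (E)-allylic alcohol under reagent control by the D-tartrate sets C2 (R) and C3 (S) as the trans oxirane.

Step 12
Reactants: 17 diepoxy alcohol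
Product: 18 2,3:4,5-diepoxy-4-methyl-8-(PMB-oxy)-6-(TBS-oxy)-7-(TES-oxy)octanal
Conditions: Dess–Martin periodinane, NaHCO3, CH2Cl2, 0 °C → rt
Reagents that add atoms: none
Why: Buffered Dess–Martin oxidation gives the α,β-epoxy aldehyde without epimerising C2.

Step 13
Reactants: 19 methyl 3-hydroxypropanoate
Product: 20 methyl 3-(TES-oxy)propanoate
Conditions: Et3SiCl, imidazole, CH2Cl2, 0 °C → rt
Reagents that add atoms: chlorotriethylsilane, CC[Si](Cl)(CC)CC
Why: Silylation of the primary hydroxyl gives the C9–C10–C14 unit with C9 carrying the same silyl group as C7.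

Step 14
Reactants: 18 diepoxy aldehyde; 20 methyl 3-(TES-oxy)propanoate
Product: 22 methyl 3-hydroxy-2-[(TES-oxy)methyl] ester adduct at C1 (mixture at C1 and C10), via lithium enolate 21 (not isolated)
Conditions: LiN(i-Pr)2, THF, −78 °C; then 18, −78 °C; aq. NH4Cl
Reagents that add atoms: none
Why: Aldol addition of the lithium ester enolate to the aldehyde at −78 °C, where the β-silyloxy enolate does not eliminate; both new centres are removed in the next step.

Step 15
Reactants: 22 β-hydroxy ester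
Product: 24 methyl (E)-enoate with the ester carbon C14 trans and C9H2OTES cis to C2, via mesylate 23 (not isolated)
Conditions: MeSO2Cl, Et3N, CH2Cl2, 0 °C; then 1,8-diazabicyclo[5.4.0]undec-7-ene, rt
Reagents that add atoms: none
Why: Mesylation followed by E1cB elimination through the ester enolate gives the thermodynamically preferred trisubstituted enoate with the ester trans to C2, which fixes C9 cis to C2 and hence the later Z ring alkene.

Step 16
Reactants: 24 enoate
Product: 25 C14 allylic alcohol (C14H2OH trans and C9H2OTES cis to C2)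
Conditions: (i-Bu)2AlH (2.2 equiv), CH2Cl2, −78 °C
Reagents that add atoms: none
Why: 1,2-Reduction of the only ester present to the primary allylic alcohol.

Step 17
Reactants: 25 C14 allylic alcohol; 26 3-methylbut-2-enoic acid
Product: 27 C14 senecioate
Conditions: N,N'-dicyclohexylcarbodiimide, 4-(dimethylamino)pyridine (cat.), CH2Cl2, 0 °C
Reagents that add atoms: none
Why: Steglich esterification of the only free hydroxyl, with the free acid and neither acid chloride nor trialkylamine, so that no vinylketene forms and the ester stays conjugated.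

Step 18
Reactants: 27 senecioate
Product: 28 7,9-diol (C6 still O-TBS)
Conditions: HF·pyridine, pyridine, THF, 0 °C
Reagents that add atoms: none
Why: Buffered fluoride cleaves the primary allylic and the secondary TES ethers much faster than the hindered secondary TBS ether.

Step 19
Reactants: 28 7,9-diol
Product: 29 seco keto-enal (2R,3S,4S,5S,6S; C9 (Z)-enal, C7 ketone, C8H2OPMB, C6 OTBS, C14 OSen)
Conditions: Dess–Martin periodinane (3 equiv), NaHCO3, CH2Cl2, 0 °C → rt
Reagents that add atoms: none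
Why: Dess–Martin oxidation converts the allylic primary alcohol to the (Z)-enal and the secondary alcohol to the ketone under neutral conditions that do not isomerise the enal or epimerise C6.

Step 20
Reactants: 29 seco keto-enal
Product: 32 ten-membered C7 ketone with C8 OPMB and C9 hydroxyl (2R,3S,4S,5S,6S,8S,9R), via boron enolate 30 (not isolated), via boron aldolate 31 (not isolated)
Conditions: n-Bu2BOTf, i-Pr2NEt, CH2Cl2 (about 0.002 M), −78 → −20 °C; then pH 7 buffer (NaH2PO4/Na2HPO4), MeOH, 30% H2O2, 0 °C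
Reagents that add atoms: none
Why: The boron triflate and amine enolise the C7 ketone at the C8 methylene, which is activated by the ether oxygen and unhindered, to give the (Z)-enolborinate 30; its boron then binds the C9 aldehyde and C8 adds 1,2 through a closed six-membered chair transition state. The closest known reaction type is the syn-selective boron aldol addition of α-alkoxy or α-silyloxy methyl ketones that carry an α'-oxygenated stereocentre, together with macrocyclising intramolecular aldol additions. The ten-membered carbocycle is closed by the C8–C9 bond (enolate carbon to aldehyde carbon) in a 10-(enolendo)-exo-trig mode. C8 is controlled by C6: with the C6–OSi bond anti to the enolate C–O bond the tether through C5 lies on one enolate face, so C9 reaches C8 only from that face, which gives (8S). C9 is controlled by the enolate geometry, because the (Z)-enolate with the enal residue pseudo-equatorial in the chair gives the 8,9-syn adduct (9R). The step needs enolisation at C8 and not C6 (secured by the tertiary, silyloxy-bearing C6), 1,2- and not 1,4-addition (secured by the boron-bound closed transition state) and ring closure instead of oligomerisation (secured by high dilution and by the (Z)-alkene and two oxiranes that fold the chain); no reducing metal is present, so the vinyl oxirane stays intact.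

Step 21
Reactants: 33 [(2R)-2-methyloxiran-2-yl]methanol
Product: 34 (2S)-2-methyloxirane-2-carboxylic acid
Conditions: RuCl3·xH2O (cat.), NaIO4, MeCN/EtOAc/H2O, 0 °C → rt; used at once
Reagents that add atoms: water, O
Why: Ruthenium tetroxide oxidation (catalytic RuCl3 with periodate) of the primary alcohol to the acid leaves the quaternary centre untouched, the descriptor changing from R to S only through the priority change.

Step 22
Reactants: 32 ten-membered aldol adduct; 34 (2S)-2-methyloxirane-2-carboxylic acid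
Product: 36 C9 (2S)-2-methyloxirane-2-carboxylate of 32, via mixed anhydride 35 (not isolated)
Conditions: 2,4,6-Cl3C6H2COCl, Et3N, THF, 0 °C; then 32, 4-(dimethylamino)pyridine, toluene, 0 °C → rt
Reagents that add atoms: none
Why: Yamaguchi esterification couples the hindered tertiary acid with the hindered allylic C9 hydroxyl with retention at C9.

Step 23
Reactants: 36 C9 ester
Product: 37 C6 alcohol (α-hydroxy ketone)
Conditions: HF·pyridine, pyridine, THF, 0 °C → rt
Reagents that add atoms: none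
Why: Acidic buffered fluoride removes the TBS ether, which is activated by the adjacent ketone, without the base that would eliminate the β-acyloxy group.

Step 24
Reactants: 1 4-methoxybenzyl alcohol; 38 methyl 2-(dimethoxyphosphoryl)prop-2-enoate
Product: 39 methyl 2-(dimethoxyphosphoryl)-3-(PMB-oxy)propanoate
Conditions: 1,8-diazabicyclo[5.4.0]undec-7-ene (cat.), THF, 0 °C → rt
Reagents that add atoms: none
Why: Base-catalysed oxa-Michael addition of the alcohol to the doubly activated acrylate installs C13 as its PMB ether.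

Step 25
Reactants: 39 phosphonate methyl ester
Product: 40 2-(dimethoxyphosphoryl)-3-(PMB-oxy)propanoic acid
Conditions: LiOH·H2O (1.05 equiv), THF/H2O, 0 °C; then cold 1 M HCl
Reagents that add atoms: lithium hydroxide, [Li+].[OH-]
Why: Saponification of the carboxylic methyl ester is faster than attack on the phosphonate esters, and short cold treatment limits retro-Michael loss of the alkoxide.

Step 26
Reactants: 37 C6 alcohol; 40 phosphonate acid
Product: 41 C6 2-(dimethoxyphosphoryl)-3-(PMB-oxy)propanoate (epimers at the phosphonate carbon)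
Conditions: N,N'-dicyclohexylcarbodiimide, 4-(dimethylamino)pyridine (cat.), CH2Cl2, 0 °C
Reagents that add atoms: none
Why: Steglich esterification of a phosphonoacetic acid proceeds through the very reactive phosphonoketene and acylates the hindered α-ketol.

Step 27
Reactants: 41 C6 phosphonoester
Product: 42 6,12-butenolide with C8 OPMB and C13 OPMB (2R,3S,4S,5S,6R,8R,9R)
Conditions: LiCl, i-Pr2NEt, MeCN, 0 °C → rt
Reagents that add atoms: none
Why: Intramolecular Horner–Wadsworth–Emmons olefination under the mild LiCl/amine conditions forms C11=C7 and closes the five-membered lactone, the lithium-chelated phosphonate being more acidic than the C8 proton.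

Step 28
Reactants: 42 bis-PMB butenolide
Product: 43 8,13-diol
Conditions: DDQ, CH2Cl2/pH 7 buffer (NaH2PO4/Na2HPO4), 0 °C → rt
Reagents that add atoms: none
Why: Oxidative cleavage of both PMB ethers by DDQ under near-neutral conditions tolerates the oxiranes, esters and butenolide.

Step 29
Reactants: 43 8,13-diol
Product: 44 CNP0279449.1
Conditions: Ac2O, pyridine, 4-(dimethylamino)pyridine (cat.), CH2Cl2, 0 °C
Reagents that add atoms: acetic anhydride, CC(=O)OC(C)=O
Why: Fast acetylation of the primary C13 and secondary C8 hydroxyls at 0 °C outruns acyl migration from C9 and translactonisation to C8.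

**Compound list**

1 | 4-methoxybenzyl alcohol | COc1ccc(CO)cc1 | starting material
2 | 3-bromoprop-1-ene (allyl bromide) | C=CCBr | starting material
3 | 1-methoxy-4-[(prop-2-en-1-yloxy)methyl]benzene (allyl PMB ether) | C=CCOCc1ccc(OC)cc1 | intermediate
4 | 3-{[(4-methoxybenzyl)oxy]methyl}-1,2,4-trioxolane (ozonide) | COc1ccc(COCC2OOCO2)cc1 | intermediate
5 | 2-[(4-methoxybenzyl)oxy]acetaldehyde | COc1ccc(COCC=O)cc1 | intermediate
6 | 3-methylfuran-2(5H)-one | CC1=CCOC1=O | starting material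
7 | trimethyl[(3-methylfuran-2-yl)oxy]silane | Cc1ccoc1O[Si](C)(C)C | intermediate
8 | (5S)-3-methyl-5-[(1R)-2-(PMB-oxy)-1-(trimethylsilyloxy)ethyl]furan-2(5H)-one | CC1=C[C@@H]([C@H](O[Si](C)(C)C)COCc2ccc(OC)cc2)OC1=O | intermediate
9 | (5S)-5-[(1R)-1-hydroxy-2-(PMB-oxy)ethyl]-3-methylfuran-2(5H)-one | CC1=C[C@@H]([C@H](O)COCc2ccc(OC)cc2)OC1=O | intermediate
10 | (5S)-3-methyl-5-[(1R)-2-(PMB-oxy)-1-(TES-oxy)ethyl]furan-2(5H)-one | CC1=C[C@@H]([C@H](O[Si](CC)(CC)CC)COCc2ccc(OC)cc2)OC1=O | intermediate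
11 | (5S)-3-methyl-5-[(1R)-2-(PMB-oxy)-1-(TES-oxy)ethyl]-2,5-dihydrofuran-2-ol (anomers) | CC1=C[C@@H]([C@H](O[Si](CC)(CC)CC)COCc2ccc(OC)cc2)OC1O | intermediate
12 | ethyl (triphenyl-λ5-phosphanylidene)acetate | CCOC(=O)C=P(c1ccccc1)(c1ccccc1)c1ccccc1 | starting material
13 | ethyl (2E,4Z,6S,7R)-6-hydroxy-4-methyl-8-(PMB-oxy)-7-(TES-oxy)octa-2,4-dienoate | CCOC(=O)/C=C/C(C)=C\[C@H](O)[C@H](O[Si](CC)(CC)CC)COCc1ccc(OC)cc1 | intermediate
14 | ethyl (2E)-4,5-epoxy-6-hydroxy-4-methyl-8-(PMB-oxy)-7-(TES-oxy)oct-2-enoate (cis-oxirane, threo to 6-OH) | CCOC(=O)/C=C/[C@@]1(C)O[C@H]1[C@H](O)[C@H](O[Si](CC)(CC)CC)COCc1ccc(OC)cc1 | intermediate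
15 | 6-O-TBS ether of 14 | CCOC(=O)/C=C/[C@@]1(C)O[C@H]1[C@H](O[Si](C)(C)C(C)(C)C)[C@H](O[Si](CC)(CC)CC)COCc1ccc(OC)cc1 | intermediate
16 | (2E)-4,5-epoxy-4-methyl-8-(PMB-oxy)-6-(TBS-oxy)-7-(TES-oxy)oct-2-en-1-ol | OC/C=C/[C@@]1(C)O[C@H]1[C@H](O[Si](C)(C)C(C)(C)C)[C@H](O[Si](CC)(CC)CC)COCc1ccc(OC)cc1 | intermediate
17 | (2R,3S,4S,5S,6S,7R)-2,3:4,5-diepoxy-4-methyl-8-(PMB-oxy)-6-(TBS-oxy)-7-(TES-oxy)octan-1-ol | OC[C@H]1O[C@@H]1[C@@]1(C)O[C@H]1[C@H](O[Si](C)(C)C(C)(C)C)[C@H](O[Si](CC)(CC)CC)COCc1ccc(OC)cc1 | intermediate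
18 | 2,3:4,5-diepoxy-4-methyl-8-(PMB-oxy)-6-(TBS-oxy)-7-(TES-oxy)octanal (configuration as 17) | O=C[C@H]1O[C@@H]1[C@@]1(C)O[C@H]1[C@H](O[Si](C)(C)C(C)(C)C)[C@H](O[Si](CC)(CC)CC)COCc1ccc(OC)cc1 | intermediate
19 | methyl 3-hydroxypropanoate | COC(=O)CCO | starting material
20 | methyl 3-[(triethylsilyl)oxy]propanoate | COC(=O)CCO[Si](CC)(CC)CC | intermediate
21 | lithium enolate of 20 | CO/C(O[Li])=C\CO[Si](CC)(CC)CC | intermediate
22 | aldol adduct of 18 and 20 (C1 carbinol, C10 bearing CO2Me and CH2OTES; mixture at C1 and C10) | COC(=O)C(CO[Si](CC)(CC)CC)C(O)[C@H]1O[C@@H]1[C@@]1(C)O[C@H]1[C@H](O[Si](C)(C)C(C)(C)C)[C@H](O[Si](CC)(CC)CC)COCc1ccc(OC)cc1 | intermediate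
23 | C1 methanesulfonate of 22 | COC(=O)C(CO[Si](CC)(CC)CC)C(OS(C)(=O)=O)[C@H]1O[C@@H]1[C@@]1(C)O[C@H]1[C@H](O[Si](C)(C)C(C)(C)C)[C@H](O[Si](CC)(CC)CC)COCc1ccc(OC)cc1 | intermediate
24 | methyl (E)-enoate, CO2Me (C14) trans and CH2OTES (C9) cis to C2 | COC(=O)/C(CO[Si](CC)(CC)CC)=C/[C@H]1O[C@@H]1[C@@]1(C)O[C@H]1[C@H](O[Si](C)(C)C(C)(C)C)[C@H](O[Si](CC)(CC)CC)COCc1ccc(OC)cc1 | intermediate
25 | C14 allylic alcohol from 24 | OC/C(CO[Si](CC)(CC)CC)=C/[C@H]1O[C@@H]1[C@@]1(C)O[C@H]1[C@H](O[Si](C)(C)C(C)(C)C)[C@H](O[Si](CC)(CC)CC)COCc1ccc(OC)cc1 | intermediate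
26 | 3-methylbut-2-enoic acid | CC(C)=CC(O)=O | starting material
27 | C14 3-methylbut-2-enoate of 25 | CC(C)=CC(=O)OC/C(CO[Si](CC)(CC)CC)=C/[C@H]1O[C@@H]1[C@@]1(C)O[C@H]1[C@H](O[Si](C)(C)C(C)(C)C)[C@H](O[Si](CC)(CC)CC)COCc1ccc(OC)cc1 | intermediate
28 | 7,9-diol (C6 OTBS, C8 OPMB, C14 OSen) | CC(C)=CC(=O)OC/C(CO)=C/[C@H]1O[C@@H]1[C@@]1(C)O[C@H]1[C@H](O[Si](C)(C)C(C)(C)C)[C@H](O)COCc1ccc(OC)cc1 | intermediate
29 | seco (Z)-enal alkoxymethyl ketone (2R,3S,4S,5S,6S) | O=C/C(COC(=O)C=C(C)C)=C\[C@H]1O[C@@H]1[C@@]1(C)O[C@H]1[C@H](O[Si](C)(C)C(C)(C)C)C(=O)COCc1ccc(OC)cc1 | intermediate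
30 | (Z)-dibutylboron enolate of 29 (C7=C8, OPMB cis to OB) | O=C/C(COC(=O)C=C(C)C)=C\[C@H]1O[C@@H]1[C@@]1(C)O[C@H]1[C@H](O[Si](C)(C)C(C)(C)C)/C(OB(CCCC)CCCC)=C/OCc1ccc(OC)cc1 | intermediate
31 | C9 O-dibutylboryl aldolate of 32 | O=C1[C@@H](OCc2ccc(OC)cc2)[C@H](OB(CCCC)CCCC)/C(COC(=O)C=C(C)C)=C\[C@H]2O[C@@H]2[C@@]2(C)O[C@H]2[C@@H]1O[Si](C)(C)C(C)(C)C | intermediate
32 | ten-membered C7 ketone, C8 OPMB, C9 OH, C6 OTBS (2R,3S,4S,5S,6S,8S,9R; 1(10)Z) | O=C1[C@@H](OCc2ccc(OC)cc2)[C@H](O)/C(COC(=O)C=C(C)C)=C\[C@H]2O[C@@H]2[C@@]2(C)O[C@H]2[C@@H]1O[Si](C)(C)C(C)(C)C | intermediate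
33 | [(2R)-2-methyloxiran-2-yl]methanol | OC[C@]1(C)CO1 | starting material
34 | (2S)-2-methyloxirane-2-carboxylic acid | OC(=O)[C@]1(C)CO1 | intermediate
35 | mixed anhydride of 34 with 2,4,6-trichlorobenzoic acid | O=C(OC(=O)[C@]1(C)CO1)c1c(Cl)cc(Cl)cc1Cl | intermediate
36 | C9 (2S)-2-methyloxirane-2-carboxylate of 32 | O=C1[C@@H](OCc2ccc(OC)cc2)[C@H](OC(=O)[C@]3(C)CO3)/C(COC(=O)C=C(C)C)=C\[C@H]2O[C@@H]2[C@@]2(C)O[C@H]2[C@@H]1O[Si](C)(C)C(C)(C)C | intermediate
37 | C6 alcohol from 36 | O=C1[C@@H](OCc2ccc(OC)cc2)[C@H](OC(=O)[C@]3(C)CO3)/C(COC(=O)C=C(C)C)=C\[C@H]2O[C@@H]2[C@@]2(C)O[C@H]2[C@@H]1O | intermediate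
38 | methyl 2-(dimethoxyphosphoryl)prop-2-enoate | COC(=O)C(=C)P(=O)(OC)OC | starting material
39 | methyl 2-(dimethoxyphosphoryl)-3-[(4-methoxybenzyl)oxy]propanoate | COC(=O)C(COCc1ccc(OC)cc1)P(=O)(OC)OC | intermediate
40 | 2-(dimethoxyphosphoryl)-3-[(4-methoxybenzyl)oxy]propanoic acid | OC(=O)C(COCc1ccc(OC)cc1)P(=O)(OC)OC | intermediate
41 | C6 2-(dimethoxyphosphoryl)-3-(PMB-oxy)propanoate of 37 | O=C1[C@@H](OCc2ccc(OC)cc2)[C@H](OC(=O)[C@]3(C)CO3)/C(COC(=O)C=C(C)C)=C\[C@H]2O[C@@H]2[C@@]2(C)O[C@H]2[C@@H]1OC(=O)C(COCc1ccc(OC)cc1)P(=O)(OC)OC | intermediate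
42 | 6,12-butenolide with C8 OPMB and C13 OPMB | COc1ccc(COCC2=C3[C@@H](OCc4ccc(OC)cc4)[C@H](OC(=O)[C@]4(C)CO4)/C(COC(=O)C=C(C)C)=C\[C@H]4O[C@@H]4[C@@]4(C)O[C@H]4[C@@H]3OC2=O)cc1 | intermediate
43 | 8,13-diol butenolide | OCC1=C2[C@@H](O)[C@H](OC(=O)[C@]3(C)CO3)/C(COC(=O)C=C(C)C)=C\[C@H]3O[C@@H]3[C@@]3(C)O[C@H]3[C@@H]2OC1=O | intermediate
44 | CNP0279449.1 (2R,3S,4S,5S,6R,8R,9R; 1(10)Z; glycidate S) | CC(=O)OCC1=C2[C@@H](OC(C)=O)[C@H](OC(=O)[C@]3(C)CO3)/C(COC(=O)C=C(C)C)=C\[C@H]3O[C@@H]3[C@@]3(C)O[C@H]3[C@@H]2OC1=O | target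

**Step count**

Total steps: 29. Longest linear sequence: 24 steps (1 → 3 → 5 → 9 → … → 29 → 32 → 36 → 37 → 41 → 42 → 43 → 44).

**Steps most likely to fail**

Step 20. The ring may close through a transition state with the enal residue pseudo-axial or through a boat, so facial selectivity at the aldehyde may be poor, and intermolecular aldol addition may compete. Fallback: setting out from 29, the closure is run as before and the C9 configuration it delivers is accepted; the 9-epimeric aldol adduct F1 is then esterified with acid 34 under Mitsunobu conditions (PPh3, diisopropyl azodicarboxylate, THF, 0 °C). C9 is then set by SN2 inversion instead of by the C–C bond formation, and the sequence comes back at 36.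

Step 27. The base may remove the C8 proton of the β-acyloxy ketone and expel the C9 carboxylate (E1cB) faster than the phosphonate carbanion adds to C7. Fallback: setting out from 32, the C9 hydroxyl is first masked as a poor leaving group and the ester is introduced after the lactone. i-Pr3SiOTf/2,6-lutidine gives the 9-O-triisopropylsilyl ether F2. HF·pyridine removes only the TBS group to give the C6 alcohol F3. Acid 40 with the carbodiimide gives the C6 phosphonoester F4. LiCl/i-Pr2NEt closes the 9-silyloxy butenolide F5. Prolonged HF·pyridine frees the 9-hydroxy butenolide F6, and Yamaguchi esterification with 34 comes back at 42.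

Step 7. The lactol may lose water to the aromatic furan, the open hydroxy enal may isomerise from Z to E, or the C6 hydroxyl may add in conjugate fashion to the new enoate. Fallback: setting out from 10, the lactol is avoided. Excess (i-Bu)2AlH (−78 → 0 °C) gives the (Z)-enediol F7. m-CPBA, directed by the C6 hydroxyl, gives the epoxy diol F8. Pivaloyl chloride/pyridine acylates the primary hydroxyl (primary pivalate F9). t-BuMe2SiOTf/2,6-lutidine gives the 6-O-TBS pivalate F10. (i-Bu)2AlH removes the pivalate (primary alcohol F11). Dess–Martin oxidation gives the epoxy aldehyde F12, and Wittig reaction with 12 comes back at 15.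

**Further compounds**

F1 | step 20 | 9-epimer of 32 (8S,9S) | O=C1[C@@H](OCc2ccc(OC)cc2)[C@@H](O)/C(COC(=O)C=C(C)C)=C\[C@H]2O[C@@H]2[C@@]2(C)O[C@H]2[C@@H]1O[Si](C)(C)C(C)(C)C
F2 | step 27 | 9-O-triisopropylsilyl ether of 32 | O=C1[C@@H](OCc2ccc(OC)cc2)[C@H](O[Si](C(C)C)(C(C)C)C(C)C)/C(COC(=O)C=C(C)C)=C\[C@H]2O[C@@H]2[C@@]2(C)O[C@H]2[C@@H]1O[Si](C)(C)C(C)(C)C
F3 | step 27 | C6 alcohol with 9-O-triisopropylsilyl ether | O=C1[C@@H](OCc2ccc(OC)cc2)[C@H](O[Si](C(C)C)(C(C)C)C(C)C)/C(COC(=O)C=C(C)C)=C\[C@H]2O[C@@H]2[C@@]2(C)O[C@H]2[C@@H]1O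
F4 | step 27 | C6 2-(dimethoxyphosphoryl)-3-(PMB-oxy)propanoate of F3 | O=C1[C@@H](OCc2ccc(OC)cc2)[C@H](O[Si](C(C)C)(C(C)C)C(C)C)/C(COC(=O)C=C(C)C)=C\[C@H]2O[C@@H]2[C@@]2(C)O[C@H]2[C@@H]1OC(=O)C(COCc1ccc(OC)cc1)P(=O)(OC)OC
F5 | step 27 | 6,12-butenolide with C8 OPMB, C13 OPMB and C9 O-triisopropylsilyl | COc1ccc(COCC2=C3[C@@H](OCc4ccc(OC)cc4)[C@H](O[Si](C(C)C)(C(C)C)C(C)C)/C(COC(=O)C=C(C)C)=C\[C@H]4O[C@@H]4[C@@]4(C)O[C@H]4[C@@H]3OC2=O)cc1
F6 | step 27 | 6,12-butenolide with C8 OPMB, C13 OPMB and free C9 hydroxyl | COc1ccc(COCC2=C3[C@@H](OCc4ccc(OC)cc4)[C@H](O)/C(COC(=O)C=C(C)C)=C\[C@H]4O[C@@H]4[C@@]4(C)O[C@H]4[C@@H]3OC2=O)cc1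
F7 | step 7 | (Z)-2-methyl-6-(PMB-oxy)-5-(TES-oxy)hex-2-ene-1,4-diol (C3–C8 enediol) | OC/C(C)=C\[C@H](O)[C@H](O[Si](CC)(CC)CC)COCc1ccc(OC)cc1
F8 | step 7 | C4–C5 cis-epoxy diol of F7 (threo to the C6 hydroxyl) | OC[C@@]1(C)O[C@H]1[C@H](O)[C@H](O[Si](CC)(CC)CC)COCc1ccc(OC)cc1
F9 | step 7 | primary (C3) pivalate of F8 | CC(C)(C)C(=O)OC[C@@]1(C)O[C@H]1[C@H](O)[C@H](O[Si](CC)(CC)CC)COCc1ccc(OC)cc1
F10 | step 7 | 6-O-TBS ether of F9 | CC(C)(C)C(=O)OC[C@@]1(C)O[C@H]1[C@H](O[Si](C)(C)C(C)(C)C)[C@H](O[Si](CC)(CC)CC)COCc1ccc(OC)cc1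
F11 | step 7 | C3 primary alcohol (C6 OTBS, C7 OTES) | OC[C@@]1(C)O[C@H]1[C@H](O[Si](C)(C)C(C)(C)C)[C@H](O[Si](CC)(CC)CC)COCc1ccc(OC)cc1
F12 | step 7 | C3 epoxy aldehyde (C6 OTBS, C7 OTES) | O=C[C@@]1(C)O[C@H]1[C@H](O[Si](C)(C)C(C)(C)C)[C@H](O[Si](CC)(CC)CC)COCc1ccc(OC)cc1
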